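The route rests on cutting C6–C7, the bond shared by the cyclodeca-1(10),4-diene ring and the α-methylene-γ-butyrolactone ring. C7–C11(=C13)–C12 next to carbinol C6 is the retron of a 2-(alkoxycarbonyl)allylation, so both carbons start as electrophiles: C6 as a (Z)-enal and C7 as the γ-terminus of a 2-(bromomethyl)enoate. Chromium(II) reverses the polarity of the allyl bromide. One operation then closes the ten-membered ring, sets C6 and C7, unveils the exocyclic methylene and lactonises. The precursor is an open chain assembled from neryl acetate (C1–C6, 4Z alkene), an L-tartrate acetonide (C7–C9, stereocentres C8 and C9), a bromo ylide (C10, C14) and methyl acrylate (C11–C13).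

Key step: step 9

Remark: germacrane numbering is used throughout (C6 lactone carbinol, C7 fusion carbon bearing C11, C8/C9 angelate carbons, C10 bears carboxyl C14, C4 bears methyl C15, C11=C13 methylene, C12 lactone carbonyl). Both ring alkenes are cis within the ring, that is 4Z and, because the carboxyl outranks C9, 1(10)E.

Step 1
Reactants: 1 neryl acetate
Product: 3 (4Z)-6-acetoxy-4-methylhex-4-enal, via epoxide 2 (not isolated)
Conditions: mCPBA (1.05 equiv), CH2Cl2, 0 °C; crude 2, H5IO6, THF/H2O, 0 °C
Reagents that add atoms: mCPBA O=C(OO)c1cccc(Cl)c1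
Why: Prilezhaev epoxidation should pick the remote electron-rich alkene (the other one is deactivated by the allylic acetate), and Malaprade-type periodic acid cleavage of the epoxide removes the isopropylidene carbons while the Z alkene of the terpene is kept as C4=C5.

Step 2
Reactants: 3 (4Z)-6-acetoxy-4-methylhex-4-enal; 4 tert-butyl (triphenylphosphoranylidene)acetate
Product: 6 tert-butyl (2Z,6Z)-8-acetoxy-2-bromo-6-methylocta-2,6-dienoate, via bromo ylide 5 (not isolated)
Conditions: 4, NBS, CH2Cl2, −20 °C; then 3, −20 °C to rt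
Reagents that add atoms: N-bromosuccinimide O=C1CCC(=O)N1Br
Why: Wittig olefination with the stabilised ylide brominated in situ should place the ester trans to the chain, which is the C1=C10 geometry of the target with bromine holding the place of C9.

Step 3
Reactants: 7 dimethyl 2,3-O-isopropylidene-L-tartrate
Product: 8 (4R,5R)-5-(methoxycarbonyl)-2,2-dimethyl-1,3-dioxolane-4-carboxylic acid
Conditions: KOH (1.0 equiv), MeOH, 0 °C to rt; then aq. HCl
Reagents that add atoms: potassium hydroxide [K+].[OH-]
Why: Mono-saponification of a C2-symmetric diester can give only one mono-acid because the two ester groups are homotopic, and the carboxylate formed resists a second hydrolysis.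

Step 4
Reactants: 6 tert-butyl (2Z,6Z)-8-acetoxy-2-bromo-6-methylocta-2,6-dienoate; 8 (4R,5R)-5-(methoxycarbonyl)-2,2-dimethyl-1,3-dioxolane-4-carboxylic acid
Product: 9 methyl (4R,5S)-5-[(1E,5Z)-7-acetoxy-1-(tert-butoxycarbonyl)-5-methylhepta-1,5-dien-1-yl]-2,2-dimethyl-1,3-dioxolane-4-carboxylate
Conditions: [Ir{dF(CF3)ppy}2(dtbbpy)]PF6 (1 mol %), NiCl2·glyme (10 mol %), dtbbpy (10 mol %), Cs2CO3, DMF, blue LEDs, rt
Reagents that add atoms: none
Why: Iridium/nickel metallaphotoredox decarboxylative cross-coupling of an α-oxy acid with a vinyl halide forms C9–C10 with retention of the alkene geometry, and the dioxolanyl radical should be captured anti to the neighbouring C8 ester, so the trans (threo) relation of L-tartrate is kept and C9 is set as S.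

Step 5
Reactants: 9 methyl (4R,5S)-5-[(1E,5Z)-7-acetoxy-1-(tert-butoxycarbonyl)-5-methylhepta-1,5-dien-1-yl]-2,2-dimethyl-1,3-dioxolane-4-carboxylate
Product: 10 tert-butyl (2E,6Z)-2-[(4S,5R)-5-formyl-2,2-dimethyl-1,3-dioxolan-4-yl]-8-hydroxy-6-methylocta-2,6-dienoate
Conditions: DIBAL-H (3.3 equiv), CH2Cl2, −78 °C; MeOH quench, aq. Rochelle salt
Reagents that add atoms: none
Why: In this DIBAL-H reduction the chelated aluminate of the α-alkoxy methyl ester should survive at −78 °C and release the C7 aldehyde only on work-up, the acetate is cleaved reductively in the same flask, and the bulky conjugated tert-butyl ester is left.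

Step 6
Reactants: 10 tert-butyl (2E,6Z)-2-[(4S,5R)-5-formyl-2,2-dimethyl-1,3-dioxolan-4-yl]-8-hydroxy-6-methylocta-2,6-dienoate; 11 methyl acrylate
Product: 12 tert-butyl (2E,6Z)-8-hydroxy-2-{(4S,5S)-5-[1-hydroxy-2-(methoxycarbonyl)prop-2-en-1-yl]-2,2-dimethyl-1,3-dioxolan-4-yl}-6-methylocta-2,6-dienoate (both C7 epimers)
Conditions: 11 (5 equiv), DABCO (1 equiv), 1,4-dioxane/H2O (1:1), rt
Reagents that add atoms: none
Why: The Morita–Baylis–Hillman reaction works well on activated α-alkoxy aldehydes and adds C11–C13; the new carbinol centre at C7 forms as a mixture that is erased in step 8.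

Step 7
Reactants: 12 tert-butyl (2E,6Z)-8-hydroxy-2-{(4S,5S)-5-[1-hydroxy-2-(methoxycarbonyl)prop-2-en-1-yl]-2,2-dimethyl-1,3-dioxolan-4-yl}-6-methylocta-2,6-dienoate
Product: 13 tert-butyl (2E,6Z)-2-{(4S,5S)-5-[1-hydroxy-2-(methoxycarbonyl)prop-2-en-1-yl]-2,2-dimethyl-1,3-dioxolan-4-yl}-6-methyl-8-oxoocta-2,6-dienoate (both C7 epimers)
Conditions: TEMPO (10 mol %), PhI(OAc)2 (1.1 equiv), CH2Cl2, rt
Reagents that add atoms: none
Why: The TEMPO/PhI(OAc)2 oxidation prefers the primary allylic alcohol over the hindered secondary one and is known to turn nerol into neral without Z/E isomerisation.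

Step 8
Reactants: 13 tert-butyl (2E,6Z)-2-{(4S,5S)-5-[1-hydroxy-2-(methoxycarbonyl)prop-2-en-1-yl]-2,2-dimethyl-1,3-dioxolan-4-yl}-6-methyl-8-oxoocta-2,6-dienoate
Product: 14 tert-butyl (2E,6Z)-2-{(4S,5S)-5-[(1Z)-3-bromo-2-(methoxycarbonyl)prop-1-en-1-yl]-2,2-dimethyl-1,3-dioxolan-4-yl}-6-methyl-8-oxoocta-2,6-dienoate
Conditions: NBS, Me2S, CH2Cl2, 0 °C to rt
Reagents that add atoms: N-bromosuccinimide O=C1CCC(=O)N1Br
Why: Corey–Kim-type activation of the Baylis–Hillman alcohol followed by SN2′ attack of bromide at the terminal methylene should give the rearranged (Z)-2-(bromomethyl)enoate under neutral conditions that spare the enal and the acetonide.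

Step 9
Reactants: 14 tert-butyl (2E,6Z)-2-{(4S,5S)-5-[(1Z)-3-bromo-2-(methoxycarbonyl)prop-1-en-1-yl]-2,2-dimethyl-1,3-dioxolan-4-yl}-6-methyl-8-oxoocta-2,6-dienoate
Product: 17 tert-butyl (1(10)E,4Z,6R,7S,8S,9S)-8,9-(isopropylidenedioxy)-12-oxo-6,12-epoxygermacra-1(10),4,11(13)-trien-14-oate, via allylchromium(III) species 15 (not isolated), via chromium(III) alkoxide 16 (not isolated)
Conditions: CrCl2 (8 equiv), 4 Å MS, DMF/THF, rt, syringe-pump addition of 14 (final 2 mM); aq. work-up
Reagents that add atoms: none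
Why: Two chromium(II) ions reduce the C13–Br bond to allylchromium(III) 15, which reverses the polarity of the C13–C11=C7 unit; its γ-carbon C7 then adds to the C6 aldehyde through a Zimmerman–Traxler chair to give alkoxide 16, whose O6 acylates on the C12 methyl ester. The closest known reaction types are the Nozaki–Hiyama allylation with 2-(alkoxycarbonyl)allyl bromides, which gives α-methylene-γ-butyrolactones, and the chromium(II)-mediated closure of germacrane ten-membered rings from ω-formyl allylic bromides. The carbocycle closes by a 10-exo-trig carbonyl addition (SE2′ at C7, leaving C11=C13 exocyclic), and the lactone closes by a 5-exo-trig acyl substitution. The C6/C7 relation is controlled by the chair: the σ-allylchromium equilibrates and should react as the isomer with C8 trans to CH2Cr, with C5 and C8 both equatorial, which gives the anti adduct and hence the trans-fused lactone. The face of C7 is controlled by C8 through the Felkin–Anh-type arrangement known for dioxolane-substituted allylchromium reagents: the C8–O8 bond lies anti to the forming bond and H8 points toward the aldehyde chain, which avoids a syn-pentane contact with C5; this arrangement fits a boat-chair-boat-like ring with O6, O8, O9 and C11 all peripheral and should give 6R,7S. The step needs reduction of the allylic bromide before the enal or enoate (secured by the far faster C–Br reduction), γ- over α-attack (secured by the closed transition state) and ring closure over oligomerisation (secured by high dilution and by the two Z alkenes and the trans-dioxolane acting as turn elements).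

Step 10
Reactants: 17 tert-butyl (1(10)E,4Z,6R,7S,8S,9S)-8,9-(isopropylidenedioxy)-12-oxo-6,12-epoxygermacra-1(10),4,11(13)-trien-14-oate
Product: 18 tert-butyl (1(10)E,4Z,6R,7R,8S,9S)-8,9-dihydroxy-12-oxo-6,12-epoxygermacra-1(10),4,11(13)-trien-14-oate
Conditions: AcOH/H2O (4:1), 40 °C
Reagents that add atoms: none
Why: Acid-catalysed acetal hydrolysis in aqueous acetic acid should free the 8,9-diol while the tert-butyl ester, the lactone and the alkenes tolerate this weak acid.

Step 11
Reactants: 18 tert-butyl (1(10)E,4Z,6R,7R,8S,9S)-8,9-dihydroxy-12-oxo-6,12-epoxygermacra-1(10),4,11(13)-trien-14-oate; 19 angelic acid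
Product: 21 tert-butyl (1(10)E,4Z,6R,7S,8S,9S)-8,9-bis(angeloyloxy)-12-oxo-6,12-epoxygermacra-1(10),4,11(13)-trien-14-oate, via mixed anhydride 20 (not isolated)
Conditions: 19 (6 equiv), 2,4,6-trichlorobenzoyl chloride, Et3N, toluene, rt; then 18, 75 °C
Reagents that add atoms: none
Why: Yamaguchi-type mixed-anhydride esterification without a nucleophilic catalyst is the established way to transfer the angeloyl group without Z to E isomerisation, and an excess should acylate both carbinols with retention at C8 and C9.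

Step 12
Reactants: 21 tert-butyl (1(10)E,4Z,6R,7S,8S,9S)-8,9-bis(angeloyloxy)-12-oxo-6,12-epoxygermacra-1(10),4,11(13)-trien-14-oate
Product: 23 CNP0154468.1, via trimethylsilyl ester 22 (not isolated)
Conditions: TMSOTf (3 equiv), 2,6-lutidine (4 equiv), CH2Cl2, 0 °C; then pH 5 aq. buffer
Reagents that add atoms: none
Why: Silyl-triflate-mediated tert-butyl ester cleavage expels isobutene under buffered aprotic conditions, the silyl ester hydrolyses on work-up, and the angelates and the lactone, which have no tertiary alkyl–oxygen bond, should stay.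

Compound list
1 | neryl acetate [(2Z)-3,7-dimethylocta-2,6-dien-1-yl acetate] | CC(=O)OC/C=C(/C)CCC=C(C)C | starting material
2 | 6,7-epoxyneryl acetate (racemic epoxide; Z alkene kept) | CC(=O)OC/C=C(/C)CCC1OC1(C)C | intermediate
3 | (4Z)-6-acetoxy-4-methylhex-4-enal | CC(=O)OC/C=C(/C)CCC=O | intermediate
4 | tert-butyl (triphenylphosphoranylidene)acetate | CC(C)(C)OC(=O)C=P(c1ccccc1)(c1ccccc1)c1ccccc1 | starting material
5 | tert-butyl bromo(triphenylphosphoranylidene)acetate | CC(C)(C)OC(=O)C(Br)=P(c1ccccc1)(c1ccccc1)c1ccccc1 | intermediate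
6 | tert-butyl (2Z,6Z)-8-acetoxy-2-bromo-6-methylocta-2,6-dienoate | CC(=O)OC/C=C(/C)CC/C=C(/C(=O)OC(C)(C)C)Br | intermediate
7 | dimethyl (4R,5R)-2,2-dimethyl-1,3-dioxolane-4,5-dicarboxylate (dimethyl 2,3-O-isopropylidene-L-tartrate) | COC(=O)[C@@H]1OC(C)(C)O[C@H]1C(=O)OC | starting material
8 | (4R,5R)-5-(methoxycarbonyl)-2,2-dimethyl-1,3-dioxolane-4-carboxylic acid | COC(=O)[C@@H]1OC(C)(C)O[C@H]1C(=O)O | intermediate
9 | methyl (4R,5S)-5-[(1E,5Z)-7-acetoxy-1-(tert-butoxycarbonyl)-5-methylhepta-1,5-dien-1-yl]-2,2-dimethyl-1,3-dioxolane-4-carboxylate (trans-dioxolane) | CC(=O)OC/C=C(/C)CC/C=C(/C(=O)OC(C)(C)C)[C@@H]1OC(C)(C)O[C@H]1C(=O)OC | intermediate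
10 | tert-butyl (2E,6Z)-2-[(4S,5R)-5-formyl-2,2-dimethyl-1,3-dioxolan-4-yl]-8-hydroxy-6-methylocta-2,6-dienoate | OC/C=C(/C)CC/C=C(/C(=O)OC(C)(C)C)[C@@H]1OC(C)(C)O[C@H]1C=O | intermediate
11 | methyl acrylate | C=CC(=O)OC | starting material
12 | Morita–Baylis–Hillman adduct, 8S,9S, both C7 epimers, free C6 alcohol | OC/C=C(/C)CC/C=C(/C(=O)OC(C)(C)C)[C@@H]1OC(C)(C)O[C@H]1C(O)C(=C)C(=O)OC | intermediate
13 | (Z)-enal of the Morita–Baylis–Hillman adduct, 8S,9S, both C7 epimers | O=C/C=C(/C)CC/C=C(/C(=O)OC(C)(C)C)[C@@H]1OC(C)(C)O[C@H]1C(O)C(=C)C(=O)OC | intermediate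
14 | open-chain (Z)-enal (Z)-2-(bromomethyl)enoate, 8S,9S | O=C/C=C(/C)CC/C=C(/C(=O)OC(C)(C)C)[C@@H]1OC(C)(C)O[C@H]1/C=C(/C(=O)OC)CBr | intermediate
15 | allylchromium(III) dichloride, drawn as the reactive isomer with C8 trans to CH2Cr | O=C/C=C(/C)CC/C=C(/C(=O)OC(C)(C)C)[C@@H]1OC(C)(C)O[C@H]1/C=C(/C[Cr](Cl)Cl)C(=O)OC | intermediate
16 | ten-membered-ring chromium(III) alkoxide of the anti hydroxy ester | C=C(C(=O)OC)[C@H]1[C@H](O[Cr](Cl)Cl)/C=C(/C)CC/C=C(/C(=O)OC(C)(C)C)[C@@H]2OC(C)(C)O[C@@H]12 | intermediate
17 | (6R,7S,8S,9S) trans-fused α-methylene lactone, 8,9-acetonide, tert-butyl ester | C=C1C(=O)O[C@@H]2/C=C(/C)CC/C=C(/C(=O)OC(C)(C)C)[C@@H]3OC(C)(C)O[C@H]3[C@@H]12 | intermediate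
18 | (6R,7R,8S,9S) 8,9-diol lactone, tert-butyl ester | C=C1C(=O)O[C@@H]2/C=C(/C)CC/C=C(/C(=O)OC(C)(C)C)[C@H](O)[C@@H](O)[C@@H]12 | intermediate
19 | angelic acid [(2Z)-2-methylbut-2-enoic acid] | C/C=C(/C)C(=O)O | starting material
20 | angelic 2,4,6-trichlorobenzoic anhydride | C/C=C(/C)C(=O)OC(=O)c1c(Cl)cc(Cl)cc1Cl | intermediate
21 | (6R,7S,8S,9S) 8,9-bis-angelate lactone, tert-butyl ester | C=C1C(=O)O[C@@H]2/C=C(/C)CC/C=C(/C(=O)OC(C)(C)C)[C@H](OC(=O)/C(C)=C\C)[C@@H](OC(=O)/C(C)=C\C)[C@@H]12 | intermediate
22 | trimethylsilyl ester of the target | C=C1C(=O)O[C@@H]2/C=C(/C)CC/C=C(/C(=O)O[Si](C)(C)C)[C@H](OC(=O)/C(C)=C\C)[C@@H](OC(=O)/C(C)=C\C)[C@@H]12 | intermediate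
23 | CNP0154468.1, (1(10)E,4Z,6R,7S,8S,9S)-8,9-bis(angeloyloxy)-12-oxo-6,12-epoxygermacra-1(10),4,11(13)-trien-14-oic acid | C=C1C(=O)O[C@@H]2/C=C(/C)CC/C=C(/C(=O)O)[C@H](OC(=O)/C(C)=C\C)[C@@H](OC(=O)/C(C)=C\C)[C@@H]12 | target

Total step count: 12. Longest linear sequence: 11 steps (steps 1, 2 and 4–12, from neryl acetate).

Steps most likely to fail

Step 9. Three processes could spoil the closure:
- intermolecular coupling may compete with closure of the strained ring;
- allylic strain between C9 and the C12 ester may oppose the Felkin–Anh arrangement and erode the facial selectivity at C7;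
- chromium(III) may isomerise the Z enal.

The fallback changes how and from what the nucleophile is made. It sets out from 13, which is acetylated (Ac2O, pyridine) to the unrearranged Baylis–Hillman acetate F1. F1 is then cyclised by π-allylpalladium umpolung (Pd(PPh3)4 cat., InI, THF, slow addition). The allylindium is released only as fast as palladium ionises the acetate, so its concentration stays low. It adds through a closed transition state, and lactonisation brings the sequence back to 17.

Step 4. Three processes could spoil the coupling: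
- capture of the dioxolanyl radical by alkenylnickel may be slower than its conjugate addition to the bromoenoate;
- low-valent nickel may ionise the allylic acetate;
- the alkene geometry may be lost.

The fallback builds C10 as an alkyne and adds C14 later, and it sets out from 3 and 8.
- Aldehyde 3 is treated with the Ohira–Bestmann reagent (K2CO3, MeOH), which also methanolyses the acetate, to give (2Z)-3-methylhept-2-en-6-yn-1-ol F2.
- Acid 8 is converted (N-hydroxytetrachlorophthalimide, DIC) into the redox-active ester F3.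
- The alkynylzinc alkoxide of F2 is coupled with F3 by nickel-catalysed decarboxylative alkynylation to the trans-dioxolanyl alkyne F4.
- Palladium-catalysed syn hydrostannation gives the C10 vinylstannane F5.
- Iodine converts F5 into the vinyl iodide F6.
- Palladium-catalysed carbonylation (CO, t-BuOH, Et3N, DMF) gives the hydroxy diester F7.
- DIBAL-H at −78 °C takes F7 back to the route at 10.

Step 11. Acylation of the two hindered vicinal carbinols may stall. Heat and amine may move the lactone from O6 to O8. The angeloyl group may isomerise. The fallback builds the angelate double bonds on the substrate and sets out from 18. Steglich esterification at rt with the saturated, more reactive 2-(diphenoxyphosphoryl)propanoic acid gives the bis(phosphonopropanoate) F8. A Z-selective Horner–Wadsworth–Emmons reaction of this diaryl phosphonate with acetaldehyde (NaI, DBU, THF, −78 to 0 °C) then returns to 21.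

Further compounds
F1 | step 9 | Baylis–Hillman acetate of enal 13 (both C7 epimers) | O=C/C=C(/C)CC/C=C(/C(=O)OC(C)(C)C)[C@@H]1OC(C)(C)O[C@H]1C(OC(C)=O)C(=C)C(=O)OC
F2 | step 4 | (2Z)-3-methylhept-2-en-6-yn-1-ol | OC/C=C(/C)CCC#C
F3 | step 4 | tetrachlorophthalimido ester of acid 8 | COC(=O)[C@@H]1OC(C)(C)O[C@H]1C(=O)ON1C(=O)c2c(Cl)c(Cl)c(Cl)c(Cl)c2C1=O
F4 | step 4 | methyl trans-5-[(5Z)-7-hydroxy-5-methylhept-5-en-1-yn-1-yl]-2,2-dimethyl-1,3-dioxolane-4-carboxylate (8R,9S) | OC/C=C(/C)CCC#C[C@@H]1OC(C)(C)O[C@H]1C(=O)OC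
F5 | step 4 | C10 tributylvinylstannane from syn hydrostannation of F4 | OC/C=C(/C)CC/C=C(/[Sn](CCCC)(CCCC)CCCC)[C@@H]1OC(C)(C)O[C@H]1C(=O)OC
F6 | step 4 | C10 vinyl iodide | OC/C=C(/C)CC/C=C(/I)[C@@H]1OC(C)(C)O[C@H]1C(=O)OC
F7 | step 4 | hydroxy diester (deacetyl 9) | OC/C=C(/C)CC/C=C(/C(=O)OC(C)(C)C)[C@@H]1OC(C)(C)O[C@H]1C(=O)OC
F8 | step 11 | 8,9-bis[2-(diphenoxyphosphoryl)propanoate] of diol 18 | C=C1C(=O)O[C@@H]2/C=C(/C)CC/C=C(/C(=O)OC(C)(C)C)[C@H](OC(=O)C(C)P(=O)(Oc3ccccc3)Oc3ccccc3)[C@@H](OC(=O)C(C)P(=O)(Oc3ccccc3)Oc3ccccc3)[C@@H]12
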